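The data stem from a simulated flask for an exercise, and the scatter is random.

| setting | Sunday's | larch | oak |
|---|---|---|---|
| starting material | 49 mM | 49 mM | 49 mM |
| free catalyst | 0.34 mol% | 0.5 mol% | 0.65 mol% |
| remark | run made earlier |  |  |
| time |  | 2.5 min | 2.5 min |

Sunday's run (percent of the starting material charged)

| time / s | isomer of the product / % | catalyst intermediate / % | target / % | starting material / % |
|---|---|---|---|---|
| 10.0 | 0.2 | 0 | 5.8 | 94.0 |
| 20.0 | 0.9 | 0.5 | 11.3 | 88.3 |
| 40.0 | 3.2 | 0 | 19.8 | 78.2 |
| 60.0 | 5.3 | 0.8 | 25.6 | 69.9 |
| 80.0 | 7.7 | 0 | 31.9 | 60.2 |
| 120 | 12.1 | 0.5 | 40.6 | 47.3 |

(standard deviation of a reading: 0.5 percentage points)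

- what was read earlier has a scatter of 0.5 percentage points, one standard deviation
- on the list of suspects stand: starting material + free catalyst <-> catalyst intermediate; catalyst intermediate -> free catalyst + target; target + free catalyst <-> isomer of the product + free catalyst
- no earlier run changes the charge of free catalyst; that part of a forecast is a guess

- which of these there is most of at the end, counted by the starting material in it, larch (catalyst intermediate / target / starting material / isomer of the product)
- which of these there is most of at the end, counted by the starting material in it, oak (catalyst intermediate / target / starting material / isomer of the product)
- amount of the one of these that there is most of at the end, in percent of the starting material charged, larch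
- amount of the one of these that there is most of at the end, in percent of the starting material charged, oak

- The easy step comes from Sunday's flask. Let k be the fractional loss rate of starting material, −ln(fraction left)/t. It reads 0.00615 s⁻¹ at 40.0 s and 0.00624 s⁻¹ at 120 s.
- These two readings stand close together, so Sunday's rate falls in step with starting material (pseudo-first-order), and free catalyst can be frozen at its charge.
- Each suspect step that consumes starting material or target needs free catalyst. While that catalyst stays near its charge, catalyst concentration and time therefore enter as one product.
- For larch, that product over the same product at Sunday's last reading is 1.84; this ratio is the catalyst clock R. For oak, R is 2.39. The scaling with charge is a guess, since no earlier run varies it.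
- Larch starts faster than Sunday's flask by a factor of 1.47, at k = 0.550 min⁻¹; oak starts faster by 1.91, at 0.716 min⁻¹.
- The slowing comes from starting material running down. The fraction left is Sunday's last fraction raised to the power R, which gives 25.3% for larch and 16.7% for oak. Larch's rate thus ends at about a quarter of its start, and oak's at 16.7%.
- Target's share of the converted part fell on Sunday from 86.1% at 40.0 s to 77.0% at 120 s. This reckoning therefore places target below 57.5% in larch and 64.1% in oak. Carrying that fall on in a straight line against R gives a share of 65.7% in larch and 58.2% in oak. This estimate, which is no bound, puts larch at 49.1% target, 25.7% isomer of the product and 25.3% starting material, and oak at 48.5%, 34.8% and 16.7%, so this reckoning names target.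
- The forecast names target for larch at 55% and target for oak at 60.5%, holding that “the catalyst is unsaturated and the rate should scale with its charge”.
- Larch gives target at 54.1%, and oak gives target at 59.3%, so the forecast stands. Starting material left is 25.2% and 16.7%. At the end, oak's catalyst is 99.9% free and 0.0539% catalyst intermediate.

    starting material + free catalyst ⇌ catalyst intermediate (K = 52.0 M⁻¹, k = 37.6 M⁻¹ s⁻¹)
    catalyst intermediate → free catalyst + target (k = 569 s⁻¹)
    target + free catalyst ⇌ isomer of the product + free catalyst, rate k3*[free catalyst]*[target] forward; the back reaction follows from the equilibrium constant (K = 0.438, k = 53.7 M⁻¹ s⁻¹)

- The neighbouring flask repeats oak at 20 mM of starting material, with the same loading and time. Its catalyst concentration drops with the starting material, so its clock reads 0.975 against oak's 2.39. The clock gives 48.2% of starting material left, beside Sunday's last reading of 47.3%. The neighbouring flask holds 48.1% starting material, more than its 39.8% target, where Sunday's last reading shows 40.6% target. Its isomer of the product stands at 12.1%, beside Sunday's 12.1%.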